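Write the balance on the charge first: whatever isn't yet target sits in a pool, and [target] grows by a drain constant, the fraction of that pool becoming target per hour.

| flask | starting material | temperature | remark | time |
|---|---|---|---|---|
| Saturday's | 0.12 M | −10 °C | run made earlier |  |
| Thursday's | 0.19 M | 10 °C | run made earlier |  |
| autumn | 0.086 M |  | at −5 °C throughout | 30 h |
| midnight | 0.086 M |  | at 25 °C until 4.0 h, from then on at −5 °C | 8.0 h |

- Saturday's (time / h: target / %, starting material / %): 3.00: 0, 46.0; 8.00: 1.4, 13.2; 15.0: 0.7, 1.1; 30.0: 3.7, 1.7
- Thursday's (time / h: target / %, starting material / %): 1.00: 0, 0.8; 3.00: 6.5, 1.8; 6.00: 13.7, 1.4; 10.0: 21.0, 0.9; 12.0: 24.4, 0.8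

(readings scatter by 1 percentage point)

- the numbers in the tables scatter with a standard deviation of 1 percentage point
- steps under discussion: starting material -> intermediate A; intermediate B -> target; starting material <-> dormant form; intermediate A <-> intermediate B

1. which of the two ends with the higher amount of target, in percent of the starting material charged ("neither" if they lie within 2 percentage points) (autumn / midnight / neither)
2. target at the end, in percent of the starting material charged, autumn
3. target at the end, in percent of the starting material charged, midnight

Saturday's run has 1.1% starting material left at 15.0 h, and Thursday's has 0.8% at 1.00 h. So I take the pool as the charge less target and read the fall of its logarithm between two readings. That gives 0.0236 h⁻¹ on Thursday's run and 0.00107 h⁻¹ on Saturday's, the latter a rough reading, with a rise of 2.3 percentage points against a scatter of 1 point.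

The two give an apparent activation energy of 95.8 kJ mol⁻¹. The drain constant at 25 °C over that at −5 °C is then 75.3, the cold-hour factor: the number of cold hours that one warm hour is worth. At −5 °C I reckon the drain constant at 0.00243 h⁻¹. Autumn, with 30 h, should therefore reach 7.03%, and midnight, worth 305 h of cold time, 52.3%.

The forecast names midnight, with 8% for autumn and 42% for midnight: “Midnight clearly wins, assuming no concentration effect”. My midnight figure stands higher than the forecast's.

The flask gives midnight: 6.59% for autumn and 56.7% for midnight.

    starting material → intermediate A (k = 0.446 min⁻¹, Ea = 89.0 kJ mol⁻¹)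
    intermediate B → target (k = 0.443 min⁻¹, Ea = 79.0 kJ mol⁻¹)
    starting material ⇌ dormant form (K = 11.0, k = 0.0584 min⁻¹, Ea = 86.0 kJ mol⁻¹, ΔH = −34.0 kJ mol⁻¹)
    intermediate A ⇌ intermediate B (K = 1.30, k = 0.00391 min⁻¹, Ea = 97.0 kJ mol⁻¹, ΔH = 19.0 kJ mol⁻¹)
    (constants at 25 °C)

The difference in temperature programme is the main reason for the gap between the two flasks: with that difference taken away, autumn reads 59.2% in place of 6.59%. On the cold-hour factor, midnight's 305 h of cold time compares with autumn left for 300 h, which reaches 51.8%.

Repeat autumn at 20 °C, and the same reckoning makes its 30 h worth 1170 h of cold time, so 94.2% target. That neighbour flask computes to 96.1%.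

The data are simulated with made-up constants.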